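The tetrahydrofuran ring of the target consists of OCH2, CH(CH3), the ring-fusion CH and the ketal carbon. It is treated as a trans-3-benzyl-4-methyl-γ-butyrolactone whose carbonyl carbon later becomes the methyl ketal. Cutting its C4–CH3 and C3–CH2Ar bonds leads back to an enantiopure 5-menthyloxybutenolide, a methyl cuprate and the benzylic bromide of MOM-protected (R)-lasiodiplodin. The key step joins these three pieces in one flask and sets both tertiary stereocentres by relay from the acetal carbon. Borohydride excision of menthol, a single methyllithium addition and acid-induced MOM loss with ketalisation then close the pyran ring between the phenol oxygen and the ketal carbon.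

Key step: step 14

Remark on the chemistry: the macrolide is numbered as a 2-benzoxacyclododecin (C1 lactone carbonyl, O2, C3 carbinol carbon, C4–C10 methylenes, C11 aromatic CH next to the chain, C12 oxygen-bearing carbon para to the carbonyl, C13 CH between the two oxygens, C14 C–OMe); the ring alkene of the metathesis product and the hemiketal carbon of the methyllithium adducts are drawn without configuration, since the following step erases or fixes them.

Step 1
Reactants: 1 furfural
Product: 2 5-hydroxyfuran-2(5H)-one (racemic)
Conditions: O2, hν (visible), rose bengal (cat.), MeOH, 20 °C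
Reagents that add atoms: oxygen, O=O
Why: Dye-sensitised singlet-oxygen [4+2] cycloaddition to the furan gives an endoperoxide whose methanolysis expels the formyl carbon as methyl formate and leaves the γ-hydroxybutenolide (furfural photo-oxygenation); the hemiacetal carbon forms racemic and is corrected in step 2.

Step 2
Reactants: 2 5-hydroxyfuran-2(5H)-one; 3 (+)-menthol, (1S,2R,5S)-2-isopropyl-5-methylcyclohexan-1-ol
Product: 4 (5S)-5-[(1S,2R,5S)-menthyloxy]furan-2(5H)-one
Conditions: neat, 100 °C; crystallisation from petroleum ether, mother liquor re-equilibrated with camphorsulfonic acid (cat.) and recrystallised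
Reagents that add atoms: none
Why: Thermal acetalisation of the cyclic hemiacetal gives both C5 epimers, the acetal carbon equilibrates under acid, and the (5S)-epimer of the (+)-menthol series should be the crystalline one, so crystallisation with recycling (crystallisation-driven diastereomer resolution) sets C5.

Step 3
Reactants: 5 (S)-propylene oxide; 6 but-3-enylmagnesium bromide
Product: 7 (S)-hept-6-en-2-ol
Conditions: CuI (10 mol %), THF, −30 → 0 °C
Reagents that add atoms: none
Why: Copper-catalysed Grignard opening of a terminal epoxide proceeds by SN2 attack at the unsubstituted CH2, so the C–O stereocentre of 5 passes unchanged into 7.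

Step 4
Reactants: 8 methyl orsellinate (methyl 2,4-dihydroxy-6-methylbenzoate)
Product: 9 methyl 2-hydroxy-4-(methoxymethoxy)-6-methylbenzoate
Conditions: MOMCl (1.1 equiv), iPr2NEt, CH2Cl2, 0 °C
Reagents that add atoms: chloromethyl methyl ether, COCCl
Why: Williamson-type O-alkylation selects the C4 phenol because the C2 phenol is held in a hydrogen bond to the ester carbonyl and is crowded by it.

Step 5
Reactants: 9 methyl 2-hydroxy-4-(methoxymethoxy)-6-methylbenzoate
Product: 10 methyl 2-methoxy-4-(methoxymethoxy)-6-methylbenzoate
Conditions: MeI, K2CO3, DMF, 25 → 40 °C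
Reagents that add atoms: iodomethane, CI
Why: With the C4 oxygen blocked, carbonate in a dipolar aprotic solvent breaks the chelate and the remaining phenoxide is methylated by SN2 (Williamson ether synthesis).

Step 6
Reactants: 10 methyl 2-methoxy-4-(methoxymethoxy)-6-methylbenzoate; 11 allyl bromide
Product: 13 methyl 2-(but-3-enyl)-6-methoxy-4-(methoxymethoxy)benzoate, via benzylic lithium species 12 (not isolated)
Conditions: LDA (1.15 equiv), THF, −78 °C; then 11, −78 → −40 °C
Reagents that add atoms: none
Why: Lateral lithiation of the ortho-toluate gives the ester-stabilised benzylic anion 12, which the very reactive allylic bromide captures at −78 °C faster than it can condense with unlithiated ester.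

Step 7
Reactants: 13 methyl 2-(but-3-enyl)-6-methoxy-4-(methoxymethoxy)benzoate
Product: 14 2-(but-3-enyl)-6-methoxy-4-(methoxymethoxy)benzoic acid
Conditions: KOH, EtOH/H2O, reflux; then 1 M HCl to pH 4, 0 °C
Reagents that add atoms: potassium hydroxide, [K+].[OH-]
Why: Saponification of the doubly ortho-substituted methyl ester needs forcing hydroxide, which the MOM ether, the aryl methyl ether and the isolated alkene tolerate, and cold acidification to pH 4 avoids MOM loss and decarboxylation.

Step 8
Reactants: 14 2-(but-3-enyl)-6-methoxy-4-(methoxymethoxy)benzoic acid; 7 (S)-hept-6-en-2-ol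
Product: 15 (R)-hept-6-en-2-yl 2-(but-3-enyl)-6-methoxy-4-(methoxymethoxy)benzoate
Conditions: PPh3, DIAD, toluene, 0 → 25 °C
Reagents that add atoms: none
Why: Mitsunobu esterification activates the alcohol rather than the hindered acid, and the carboxylate displaces the oxyphosphonium group by SN2 with inversion, turning (S)-7 into the (R)-ester.

Step 9
Reactants: 15 (R)-hept-6-en-2-yl 2-(but-3-enyl)-6-methoxy-4-(methoxymethoxy)benzoate
Product: 16 (3R)-14-methoxy-12-(methoxymethoxy)-3-methyl-3,4,5,6,9,10-hexahydro-1H-2-benzoxacyclododecin-1-one (C7=C8 alkene, E/Z mixture)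
Conditions: second-generation Grubbs catalyst (5 mol %), CH2Cl2 (1 mM), reflux
Reagents that add atoms: none
Why: Ring-closing metathesis of two unhindered terminal alkenes at high dilution closes the 12-membered benzo-fused lactone with loss of ethene, and the alkene geometry does not matter because the double bond is hydrogenated next.

Step 10
Reactants: 16 the C7=C8 unsaturated macrolactone
Product: 17 (R)-lasiodiplodin MOM ether, (3R)-14-methoxy-12-(methoxymethoxy)-3-methyl-3,4,5,6,7,8,9,10-octahydro-1H-2-benzoxacyclododecin-1-one
Conditions: H2 (1 atm), Pd/C, EtOAc, 25 °C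
Reagents that add atoms: none
Why: Heterogeneous catalytic hydrogenation saturates the disubstituted ring alkene, and the molecule holds no benzylic C–O bond or halide that could be hydrogenolysed.

Step 11
Reactants: 17 (R)-lasiodiplodin MOM ether
Product: 18 11-iodo-(R)-lasiodiplodin MOM ether (iodine between C12–OMOM and the chain-bearing ring carbon)
Conditions: NIS (1.05 equiv), MeCN, 0 → 25 °C, dark
Reagents that add atoms: N-iodosuccinimide, O=C1CCC(=O)N1I
Why: Electrophilic aromatic iodination should go to C11, para to OMe and ortho to OMOM, rather than to C13, which is buried between two alkoxy groups, as is usual for 3,5-dialkoxyalkylbenzenes, and the neutral medium keeps the MOM group.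

Step 12
Reactants: 18 11-iodo-(R)-lasiodiplodin MOM ether
Product: 19 11-(hydroxymethyl)-(R)-lasiodiplodin MOM ether
Conditions: Bu3SnCH2OH (1.5 equiv), Pd(PPh3)4 (10 mol %), 1,4-dioxane, 100 °C
Reagents that add atoms: (tributylstannyl)methanol, CCCC[Sn](CO)(CCCC)CCCC
Why: Migita–Kosugi–Stille coupling with the hydroxymethyl stannane transfers the oxygen-activated CH2OH group in preference to butyl and tolerates the lactone and the acetal.

Step 13
Reactants: 19 11-(hydroxymethyl)-(R)-lasiodiplodin MOM ether
Product: 20 11-(bromomethyl)-(R)-lasiodiplodin MOM ether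
Conditions: CBr4, PPh3, CH2Cl2, −10 °C; short silica plug, used at once
Reagents that add atoms: carbon tetrabromide, BrC(Br)(Br)Br
Why: The Appel reaction converts the primary benzylic alcohol into the bromide under neutral conditions that spare the MOM ether, and the ionisation-prone 2,4-dialkoxybenzyl bromide is not stored.

Step 14
Reactants: 4 (5S)-5-[(1S,2R,5S)-menthyloxy]furan-2(5H)-one; 20 11-(bromomethyl)-(R)-lasiodiplodin MOM ether
Product: 23 (3S,4S,5S)-3-{[(3R)-14-methoxy-12-(methoxymethoxy)-3-methyl-1-oxo-octahydro-2-benzoxacyclododecin-11-yl]methyl}-4-methyl-5-[(1S,2R,5S)-menthyloxy]dihydrofuran-2(3H)-one (all-trans), via lithium dimethylcuprate 21 (not isolated), via lithium enolate 22 (not isolated)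
Conditions: MeLi (3.0 equiv), CuI (1.5 equiv), Et2O, 0 °C; 4 (1.6 equiv) added slowly, −78 °C; then 20 (1.0 equiv), DMPU, THF, −78 → −20 °C; aq. NH4Cl/NH3
Reagents that add atoms: methyllithium, [Li]C
Why: The cuprate binds the enoate π system of 4 and delivers methyl to C4 by oxidative addition and reductive elimination, leaving lithium enolate 22 and methylcopper, and 22 then displaces bromide from 20 by SN2 at C3, so the C4–CH3 and C3–CH2Ar bonds form in one flask and no ring is closed. The closest known reaction type is the tandem conjugate addition–enolate benzylation of 5-alkoxyfuran-2(5H)-ones used for dibenzylbutyrolactone lignans, together with cuprate addition–alkylation of butenolides in general. C4 is controlled by acetal carbon C5, whose menthyloxy group covers one face of the flat ring so that methyl enters anti to it (4S). C3 is controlled by the new C4 methyl group, the planar enolate being benzylated on the face turned away from it (3S), which gives the all-trans lactone. The step needs C-alkylation of 22 to outrun both methyl transfer from copper to 20 and attack of 22 on the macrolactone: 4 is kept in slight excess over 21 so that no dimethylcuprate survives, DMPU loosens the enolate from copper, the 2,4-dialkoxybenzyl bromide is a very fast SN2 partner used as the limiting component, and the benzoate carbonyl is walled in by its two ortho substituents.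

Step 15
Reactants: 23 the all-trans menthyloxy lactone
Product: 26 (3S,4S)-3-{[(R)-lasiodiplodin MOM ether-11-yl]methyl}-4-methyldihydrofuran-2(3H)-one (trans lactone), via formyl carboxylate 24 (not isolated), via hydroxy acid 25 (not isolated)
Conditions: NaBH4, KOH, EtOH/H2O, 0 → 25 °C; then 1 M HCl to pH 3, 0 → 25 °C
Reagents that add atoms: potassium hydroxide, [K+].[OH-]
Why: Hydroxide opens the acyl acetal, the hemiacetal so formed sheds menthol, borohydride present from the start reduces aldehyde 24 before its α-carbon can epimerise, and mild acid relactonises hydroxy acid 25 (hydrolytic reductive removal of the auxiliary), while the shielded macrolactone resists saponification and both stereocentres are retained.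

Step 16
Reactants: 26 the trans lactone
Product: 28 (3S,4S)-3-{[(R)-lasiodiplodin MOM ether-11-yl]methyl}-2,4-dimethyltetrahydrofuran-2-ol (lactol; anomers in equilibrium with the open γ-hydroxy methyl ketone), via lithium lactolate 27 (not isolated)
Conditions: MeLi (1.1 equiv), THF, −78 °C; AcOH/THF quench at −78 °C
Reagents that add atoms: methyllithium, [Li]C
Why: Nucleophilic 1,2-addition of one equivalent of methyllithium to the γ-lactone stops at tetrahedral alkoxide 27, which does not collapse at −78 °C, and the macrolactone carbonyl is protected by its two ortho substituents.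

Step 17
Reactants: 28 the lactol
Product: 30 lasiodiplactone A, via phenol hemiketal 29 (not isolated)
Conditions: 3 M aq. HCl, THF, 40 °C
Reagents that add atoms: none
Why: Acid hydrolyses the aryl MOM acetal and ionises the hemiketal to an oxocarbenium ion that the freed phenol traps in a six-membered ring closure (intramolecular ketalisation under thermodynamic control, as in furo[2,3-b]chromene ketals of the xyloketal type); only the cis-fused bicycle is free of strain, so the ring-fusion CH dictates the (S)-ketal carbon and the C-methyl group sits on the convex face.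

Compound list
1 | furfural | O=Cc1ccco1 | starting material
2 | 5-hydroxyfuran-2(5H)-one (racemic) | OC1C=CC(=O)O1 | intermediate
3 | (+)-menthol | CC(C)[C@H]1CC[C@H](C)C[C@@H]1O | starting material
4 | (5S)-5-[(1S,2R,5S)-menthyloxy]furan-2(5H)-one | O=C1C=C[C@@H](O[C@H]2C[C@@H](C)CC[C@@H]2C(C)C)O1 | intermediate
5 | (S)-propylene oxide | C[C@H]1CO1 | starting material
6 | but-3-enylmagnesium bromide | C=CCC[Mg]Br | starting material
7 | (S)-hept-6-en-2-ol | C[C@H](O)CCCC=C | intermediate
8 | methyl orsellinate | COC(=O)c1c(C)cc(O)cc1O | starting material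
9 | methyl 2-hydroxy-4-(methoxymethoxy)-6-methylbenzoate | COC(=O)c1c(C)cc(OCOC)cc1O | intermediate
10 | methyl 2-methoxy-4-(methoxymethoxy)-6-methylbenzoate | COC(=O)c1c(C)cc(OCOC)cc1OC | intermediate
11 | allyl bromide | C=CCBr | starting material
12 | benzylic lithium species of 10 | [Li]Cc1cc(OCOC)cc(OC)c1C(=O)OC | intermediate
13 | methyl 2-(but-3-enyl)-6-methoxy-4-(methoxymethoxy)benzoate | COC(=O)c1c(CCC=C)cc(OCOC)cc1OC | intermediate
14 | 2-(but-3-enyl)-6-methoxy-4-(methoxymethoxy)benzoic acid | OC(=O)c1c(CCC=C)cc(OCOC)cc1OC | intermediate
15 | (R)-hept-6-en-2-yl 2-(but-3-enyl)-6-methoxy-4-(methoxymethoxy)benzoate | COc1cc(OCOC)cc(CCC=C)c1C(=O)O[C@H](C)CCCC=C | intermediate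
16 | 7,8-didehydro-(R)-lasiodiplodin MOM ether (E/Z) | COc1cc(OCOC)cc2c1C(=O)O[C@H](C)CCCC=CCC2 | intermediate
17 | (R)-lasiodiplodin MOM ether | COc1cc(OCOC)cc2c1C(=O)O[C@H](C)CCCCCCC2 | intermediate
18 | 11-iodo-(R)-lasiodiplodin MOM ether | COc1cc(OCOC)c(I)c2c1C(=O)O[C@H](C)CCCCCCC2 | intermediate
19 | 11-(hydroxymethyl)-(R)-lasiodiplodin MOM ether | COc1cc(OCOC)c(CO)c2c1C(=O)O[C@H](C)CCCCCCC2 | intermediate
20 | 11-(bromomethyl)-(R)-lasiodiplodin MOM ether | COc1cc(OCOC)c(CBr)c2c1C(=O)O[C@H](C)CCCCCCC2 | intermediate
21 | lithium dimethylcuprate | [Li+].C[Cu-]C | intermediate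
22 | lithium enolate of (4S,5S)-4-methyl-5-menthyloxybutyrolactone | [Li+].[O-]C1=C[C@H](C)[C@@H](O[C@H]2C[C@@H](C)CC[C@@H]2C(C)C)O1 | intermediate
23 | all-trans (3S,4S,5S)-3-(macrolide-11-ylmethyl)-4-methyl-5-menthyloxybutyrolactone | COc1cc(OCOC)c(C[C@@H]3C(=O)O[C@H](O[C@H]4C[C@@H](C)CC[C@@H]4C(C)C)[C@H]3C)c2c1C(=O)O[C@H](C)CCCCCCC2 | intermediate
24 | potassium (2S,3S)-2-(macrolide-11-ylmethyl)-3-methyl-4-oxobutanoate | [K+].COc1cc(OCOC)c(C[C@H](C([O-])=O)[C@H](C)C=O)c2c1C(=O)O[C@H](C)CCCCCCC2 | intermediate
25 | (2S,3S)-4-hydroxy-2-(macrolide-11-ylmethyl)-3-methylbutanoic acid | COc1cc(OCOC)c(C[C@H](C(=O)O)[C@H](C)CO)c2c1C(=O)O[C@H](C)CCCCCCC2 | intermediate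
26 | (3S,4S)-3-(macrolide-11-ylmethyl)-4-methylbutyrolactone | COc1cc(OCOC)c(C[C@@H]3C(=O)OC[C@H]3C)c2c1C(=O)O[C@H](C)CCCCCCC2 | intermediate
27 | lithium lactolate from 26 and MeLi | [Li+].COc1cc(OCOC)c(C[C@H]3[C@H](C)COC3(C)[O-])c2c1C(=O)O[C@H](C)CCCCCCC2 | intermediate
28 | methyl lactol (2-hydroxy-2,4-dimethyltetrahydrofuran-3-ylmethyl macrolide) | COc1cc(OCOC)c(C[C@H]3[C@H](C)COC3(C)O)c2c1C(=O)O[C@H](C)CCCCCCC2 | intermediate
29 | free phenol of lactol 28 | COc1cc(O)c(C[C@H]3[C@H](C)COC3(C)O)c2c1C(=O)O[C@H](C)CCCCCCC2 | intermediate
30 | lasiodiplactone A (macrolide carbinol carbon R; ring-fusion CH S; CHCH3 S; ketal carbon S) | COc1cc2c(c3c1C(=O)O[C@H](C)CCCCCCC3)C[C@H]1[C@H](C)CO[C@@]1(C)O2 | target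

Total step count: 17. Longest linear sequence: 14 steps (steps 4–17, from methyl orsellinate).

Steps most likely to fail

1. Step 14. The copper-associated enolate may be alkylated too slowly. The methyl group left on copper may be transferred to the benzylic bromide. The bromide may decay by ionisation before it is consumed. The fallback sets out from 4 and returns at 23. The cuprate addition to 4 is run alone and quenched with aqueous NH4Cl. This gives (4S,5S)-4-methyl-5-[(1S,2R,5S)-menthyloxy]dihydrofuran-2(3H)-one F1, which is purified free of copper. Deprotonation of F1 with LDA in THF/DMPU at −78 °C regenerates enolate 22 as a pure lithium species. Bromide 20 benzylates it anti to the methyl group to give 23.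

2. Step 12. Transmetalation at the doubly ortho-substituted arylpalladium iodide may be slow, so that butyl transfer or protodeiodination takes over. The fallback sets out from 18 and returns at 19. Iodine–magnesium exchange with iPrMgCl·LiCl (THF, −20 °C) is assisted by the neighbouring OMOM oxygen and harmless to the shielded lactone. A DMF quench then gives 11-formyl-(R)-lasiodiplodin MOM ether F2. NaBH4 in MeOH at 0 °C reduces F2 to 19.

3. Step 16. The lactone may be enolised instead of attacked. A second addition may follow early collapse of the tetrahedral alkoxide. The macrolactone may be attacked. The fallback sets out from 26 and returns at 30. Petasis methylenation with Cp2TiMe2 (toluene, 70 °C, dark) is non-basic and cannot add twice. It should convert only the unhindered γ-lactone carbonyl into the exocyclic enol ether (3S,4S)-3-(macrolide-11-ylmethyl)-4-methyl-2-methylenetetrahydrofuran F3. The conditions of step 17 protonate its C=CH2 group to the same oxocarbenium ion, remove the MOM group and close the ketal to 30.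

Further compounds
F1 | step 14 | (4S,5S)-4-methyl-5-[(1S,2R,5S)-menthyloxy]dihydrofuran-2(3H)-one | O=C1C[C@H](C)[C@@H](O[C@H]2C[C@@H](C)CC[C@@H]2C(C)C)O1
F2 | step 12 | 11-formyl-(R)-lasiodiplodin MOM ether | COc1cc(OCOC)c(C=O)c2c1C(=O)O[C@H](C)CCCCCCC2
F3 | step 16 | (3S,4S)-3-(macrolide-11-ylmethyl)-4-methyl-2-methylenetetrahydrofuran | COc1cc(OCOC)c(C[C@H]3[C@H](C)COC3=C)c2c1C(=O)O[C@H](C)CCCCCCC2
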